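(The numbers in the tables come from a simulation for an exercise; the scatter is artificial.)

Percent of the X charged is the unit of every reading here, so the west flask, the one asked about, and the east run can be laid side by side despite their different charges.

| flask | X | remark | time |
|---|---|---|---|
| west | 0.10 M | the very flask that is asked about, followed so far |  |
| east | 0.067 M | run made earlier |  |
| flask | 0.10 M |  | 1.0 h |

| run | time / min | J / % | G / % | X / % |
|---|---|---|---|---|
| west | 1.67 | 5.0 | 41.4 | 27.5 |
| west | 3.00 | 9.4 | 35.2 | 22.1 |
| west | 6.00 | 10.3 | 27.1 | 16.2 |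
| west | 15.0 | 9.2 | 17.8 | 12.8 |
| west | 30.0 | 4.9 | 12.8 | 8.4 |
| east | 1.67 | 6.9 | 43.4 | 28.0 |
| east | 4.00 | 10.7 | 36.9 | 21.9 |
| east | 10.0 | 10.4 | 23.0 | 15.3 |
| east | 25.0 | 7.8 | 18.6 | 10.4 |
| east | 60.0 | 7.0 | 9.1 | 6.6 |

(each reading ± 1 percentage point)

- the moment within 1.0 h at which there is most J
- the amount of J, in percent of the X charged, at that time
- the first time at which J reaches 7.8%, in the same percent, in min



From 6.00 min in west and 10.0 min in east, G and J fall together. My own reckoning therefore treats their exchange as a quasi-equilibrium and pools those readings into s = 0.458, the late ratio: summed J over summed G. On this view J climbs while below s·G and falls once above it, so the maximum sits at their crossing.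

In west at 6.00 min, J reads 10.3% against an s·G of 12.4%; at 15.0 min it reads 9.2% against 8.15%. My bracket for the maximum is therefore these two times.

Turned round, for J to stop short of 7.8% on this view, the crossing would have to come with G under 17.0%. West G reads 27.1% at 6.00 min, far above that, and 17.8% at 15.0 min, over it by 0.80 percentage points, and west J at 6.00 min reads 2.5 points over the level.

The forecast gives 0.11 h (0.06 h to 0.18 h), 10.4% (9.5% to 11.4%) and 2.4 min (1.8 min to 3.1 min): “So there is a broad maximum near 6–7 min of about 10.4%”. That time lies at the early end of my bracket.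

The west flask gives 0.0999 h, 11.2% and 2.16 min, each inside the forecast's range.

    2 X → Z (k = 0.0580 M⁻¹ s⁻¹)
    X ⇌ E (K = 2.00, k = 0.00130 s⁻¹)
    X ⇌ G (K = 1.50, k = 0.0320 s⁻¹)
    G ⇌ J (K = 0.420, k = 0.00210 s⁻¹)
    X → D (k = 2.00 × 10⁻⁵ s⁻¹)

At the best time, west G is 26.6%, so s·G is 12.2%, above J at 11.2%. At 1.00 h, west G at 8.96% gives 4.10%, with west J at 3.87%. A neighbour flask, like west but charged with 0.40 M of X, reaches 6.66% of J at most, short of the 7.8% level. At 1.00 h its G is 3.23%, so s·G is 1.48%, and its J stands at 1.40%.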